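**Plan**

1. Retrosynthesis: cut (a) the ester C(acyl)–O bond between the two halves, (b) the O–CH2 bond of the ε-lactone, (c) the C7–C8 bond of each 2-(oxymethyl)acrylate unit (aldehyde + α-alkoxycarbonylvinyl alane), (d) ring A by a Diels–Alder disconnection (C1–C2 and C4a–C8a), and (e) ring C back to (S)-cryptone.
2. Enabling feature: the lactone segment O–C6H2–C7(CO2H)=C8H is the allylically transposed form of a Morita–Baylis–Hillman adduct of a C8 aldehyde, and the C5 carboxyl sits cis to C8 on the neighbouring ring-A carbon, so its oxygen reaches C6 through a seven-membered array.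
3. Forward, upper half: ring A by an auxiliary-controlled Diels–Alder reaction; a temporary bridged γ-lactone (C8 carboxyl onto C4) installs the C4 oxygen and is then reduced; vinylalumination at C8, acetylation and oxidation of C5 give the acetate acid; carboxylate SN2' closure forms ring B and the C7=C8 bond together.
4. Forward, lower half and union: (S)-cryptone, trans vinyl addition with enolate triflation, ozonolysis, vinylalumination, hydroxymethylation and 1,3-acetate transposition give the lower acid; esterification with the primary C4–CH2OH and one fluoride step finish.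
5. Stereochemistry: C1, C8a and C4a come from the Diels–Alder step ((E)-dienophile, endo rule, (R)-benzyloxazolidinone face control); C4 from intramolecular delivery of the C8 carboxylate; C6' from the enamine-catalysed Michael addition; C1' from copper-mediated addition anti to isopropyl; the ring-B alkene geometry from the ring; the side-chain (E)-alkene from thermodynamic acetate transposition.

Key step: step 15

Locants used below: ring A = C1 (CH–iPr), C2, C3, C4, C4a, C8a; C5 = the carbon on C4a (lactone carbonyl); C8–C7–C6 = the acrylate unit on C8a (C6 = OCH2); ring B = the ε-lactone; ring C = C1' (bears the side chain), C2'=C3', C4', C5', C6' (CH–iPr). α/β = below/above a ring drawn with its locants rising clockwise; isopropyl is 1α in ring A and 6'β in ring C.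

Assumption: compounds 1, 7, 8, 17, 18, 30, 31, 39 and all unnumbered reagents are purchasable.

**Upper half (rings A and B)**

Step 1
Reactants: 1 tert-butyl(diphenyl)(prop-2-yn-1-yloxy)silane
Product: 3 methyl 4-[(tert-butyldiphenylsilyl)oxy]but-2-ynoate, via lithium acetylide 2 (not isolated)
Conditions: n-BuLi, THF, −78 °C; then ClCO2Me, −78 → 0 °C
Reagents that add atoms: methyl chloroformate, COC(=O)Cl
Why: Lithiation of the terminal alkyne and C-acylation with a chloroformate is the standard preparation of 4-silyloxybut-2-ynoates.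

Step 2
Reactants: 3 methyl 4-[(tert-butyldiphenylsilyl)oxy]but-2-ynoate
Product: 4 methyl (2Z)-3-{[(tert-butyldiphenylsilyl)oxy]methyl}penta-2,4-dienoate
Conditions: CH2=CHMgBr, CuBr·SMe2 (1.2 equiv each), THF, −78 °C; then 3, −78 °C; NH4Cl (aq) at −78 °C
Reagents that add atoms: vinylmagnesium bromide, C=C[Mg]Br
Why: The vinylcopper reagent adds syn across the ynoate (carbocupration) and cold protonation of the alkenylcopper retains that geometry, so the ester ends cis to CH2OSi and trans to the vinyl group, the outward placement the diene terminus needs.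

Step 3
Reactants: 4 methyl (2Z)-3-{[(tert-butyldiphenylsilyl)oxy]methyl}penta-2,4-dienoate
Product: 5 (2Z)-3-{[(tert-butyldiphenylsilyl)oxy]methyl}penta-2,4-dien-1-ol
Conditions: i-Bu2AlH (2.2 equiv), CH2Cl2, −78 °C
Reagents that add atoms: none
Why: i-Bu2AlH reduces the conjugated ester 1,2 to the allylic alcohol without touching the diene geometry or the silyl ether.

Step 4
Reactants: 5 (2Z)-3-{[(tert-butyldiphenylsilyl)oxy]methyl}penta-2,4-dien-1-ol
Product: 6 (2Z)-1-[(tert-butyldimethylsilyl)oxy]-3-{[(tert-butyldiphenylsilyl)oxy]methyl}penta-2,4-diene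
Conditions: TBSCl, imidazole, CH2Cl2, 0 °C → rt
Reagents that add atoms: tert-butyldimethylsilyl chloride, CC(C)(C)[Si](C)(C)Cl
Why: Standard silylation gives a primary TBS ether that can later be removed in the presence of the more robust TBDPS ether.

Step 5
Reactants: 7 (2E)-4-methylpent-2-enoic acid; 8 (4R)-4-benzyl-1,3-oxazolidin-2-one
Product: 10 (4R)-4-benzyl-3-[(2E)-4-methylpent-2-enoyl]-1,3-oxazolidin-2-one, via mixed anhydride 9 (not isolated)
Conditions: t-BuCOCl, Et3N, THF, −20 °C; then 8, LiCl, −20 °C → rt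
Reagents that add atoms: none
Why: N-acylation of the oxazolidinone through the pivalic mixed anhydride avoids strong base and keeps the (E)-enoate intact.

Step 6
Reactants: 10 (4R)-4-benzyl-3-[(2E)-4-methylpent-2-enoyl]-1,3-oxazolidin-2-one; 6 (2Z)-1-[(tert-butyldimethylsilyl)oxy]-3-{[(tert-butyldiphenylsilyl)oxy]methyl}penta-2,4-diene
Product: 11 Diels–Alder adduct (ring-A cyclohex-3-ene: 1α-isopropyl, 8aβ-C(=O)-oxazolidinone, 4aβ-CH2OTBS, 4-CH2OTBDPS)
Conditions: Et2AlCl (1.5 equiv), CH2Cl2, −78 → −20 °C, excess 6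
Reagents that add atoms: none
Why: Lewis-acid Diels–Alder reaction of the chelated s-cis N-enoyl oxazolidinone: the diene adds to the Cα face remote from the benzyl group, the (E)-dienophile fixes C8 trans to isopropyl, the endo rule places the outward CH2OTBS cis to the carbonyl, and the substituted diene terminus bonds to Cα (ortho orientation, reinforced by the hindered β-carbon bonding to the CH2 terminus), so C1, C8a and C4a are set in one step.

Step 7
Reactants: 11 Diels–Alder adduct
Product: 13 ring-A acid (1α-isopropyl, 8aβ-CO2H, 4aβ-CH2OTBS, 4-CH2OTBDPS, C3=C4), via peroxy acid 12 (not isolated)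
Conditions: LiOH, H2O2 (30 %), THF/H2O, 0 °C; then Na2SO3 (aq); HCl to pH 3
Reagents that add atoms: hydrogen peroxide (as LiOOH), OO
Why: LiOOH attacks the exocyclic imide carbonyl selectively and releases the auxiliary without epimerising C8a, and sulfite reduces the peroxy acid.

Step 8
Reactants: 13 ring-A acid
Product: 14 bridged iodolactone (C8(=O)–O–C4 with 4β-O, 3α-iodo, 4α-CH2OTBDPS, 4aβ-CH2OTBS, 1α-isopropyl)
Conditions: I2, NaHCO3, MeCN/H2O, 0 °C, dark
Reagents that add atoms: iodine, II
Why: Iodolactonisation of the γ,δ-unsaturated acid: 5-exo attack of the 8aβ carboxylate on the iodonium ion at the nearer, more substituted carbon C4 can only occur on the β face, which sets C4 (O β, CH2OTBDPS α) and places iodine anti at C3.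

Step 9
Reactants: 14 bridged iodolactone
Product: 15 bridged γ-lactone (C8(=O)–O–C4, 4α-CH2OTBDPS, 4aβ-CH2OTBS, 1α-isopropyl)
Conditions: Bu3SnH, AIBN (cat.), toluene, 80 °C
Reagents that add atoms: none
Why: Radical chain deiodination removes the auxiliary iodine, the β-acyloxy radical being reduced faster than it rearranges.

Step 10
Reactants: 15 bridged γ-lactone
Product: 16 bridged lactol (C8 hemiacetal, both anomers)
Conditions: i-Bu2AlH (1.2 equiv), CH2Cl2, −78 °C
Reagents that add atoms: none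
Why: At −78 °C i-Bu2AlH stops at the lactol, which masks the C8 aldehyde while the bridged ring keeps C8a from epimerising.

Step 11
Reactants: 17 prop-2-ynoic acid; 18 2-(trimethylsilyl)ethanol
Product: 20 2-(trimethylsilyl)ethyl prop-2-ynoate, via O-acylisourea 19 (not isolated)
Conditions: DCC, DMAP (cat.), CH2Cl2, 0 °C → rt
Reagents that add atoms: none
Why: Carbodiimide (Steglich) esterification gives the fluoride-cleavable ester needed for the final deprotection.

Step 12
Reactants: 16 bridged lactol; 20 2-(trimethylsilyl)ethyl prop-2-ynoate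
Product: 22 Morita–Baylis–Hillman-type diol (8aβ-CH(OH)C(=CH2)CO2CH2CH2SiMe3 as both C8 epimers, 4β-OH, 4α-CH2OTBDPS, 4aβ-CH2OTBS, 1α-isopropyl), via vinylalane 21 (not isolated)
Conditions: 20 (3 equiv), i-Bu2AlH (3 equiv), HMPA, THF, 0 °C; then 16, 0 °C → rt
Reagents that add atoms: none
Why: Hydroalumination of the propiolate gives the α-alkoxycarbonylvinyl alane (vinylalumination), which adds to the aldehyde tautomer of the lactol and so delivers the Morita–Baylis–Hillman-type adduct that amine catalysis would form only sluggishly from so hindered an aldehyde; the new C8 carbinol centre is uncontrolled and is erased in step 15.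

Step 13
Reactants: 22 Morita–Baylis–Hillman-type diol
Product: 23 C8 acetate of 22
Conditions: Ac2O, pyridine, DMAP (cat.), CH2Cl2, 0 °C
Reagents that add atoms: acetic anhydride, CC(=O)OC(C)=O
Why: The secondary allylic alcohol is acetylated while the tertiary C4 hydroxyl is inert under these mild conditions.

Step 14
Reactants: 23 C8 acetate
Product: 26 acetate acid (4aβ-CO2H, 8aβ-CH(OAc)C(=CH2)CO2CH2CH2SiMe3, 4β-OH, 4α-CH2OTBDPS, 1α-isopropyl), via primary alcohol 24 (not isolated), via aldehyde 25 (not isolated)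
Conditions: CrO3, H2SO4, H2O, acetone, 0 °C
Reagents that add atoms: water, O
Why: Jones conditions cleave the primary TBS ether and oxidise the alcohol through the aldehyde to the acid in one operation, while the TBDPS ether, acetate, acrylate, silylethyl ester and tertiary alcohol should tolerate brief cold aqueous chromic acid.

Step 15
Reactants: 26 acetate acid
Product: 28 ε-lactone (ring B cis-fused to ring A: C5(=O)–O–C6H2–C7(CO2CH2CH2SiMe3)=C8H, 4β-OH, 4α-CH2OTBDPS, 1α-isopropyl), via caesium carboxylate 27 (not isolated)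
Conditions: Cs2CO3 (1.5 equiv), MeCN (0.005 M), 45 °C
Reagents that add atoms: none
Why: Deprotonation gives caesium carboxylate 27, whose oxygen adds to the unhindered terminal methylene C6 of the 2-substituted acrylate, and the resulting ester enolate expels the C8 acetate (conjugate addition–elimination, net SN2'), the reaction type established for Morita–Baylis–Hillman acetates with carboxylate and phenoxide nucleophiles. The seven-membered ring closes in a 7-endo-trig mode (O, C6, C7, C8, C8a, C4a, C5), made possible by the cis disposition of C5 and C8 on adjacent ring-A carbons. No stereocentre is created; the C8 carbinol centre (both epimers) is destroyed, and the C7=C8 geometry is fixed by the ring (C6 and C8a cis, ester exocyclic), which is the geometry of the target. The step needs site selectivity for O–C6 over O–C8 (the latter would give the isomeric five-membered lactone): C8 is sp3, secondary and flanked by the ring, so it could only be attacked by direct displacement of acetate, which should not compete, and no nucleophilic amine, phosphine or palladium catalyst is present that could interconvert the two lactones. High dilution suppresses intermolecular SN2' esterification and drives release of acetate, and the mild carbonate base should leave the tertiary C4 hydroxyl, the C4a stereocentre and the silyl groups untouched.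

Step 16
Reactants: 28 ε-lactone
Product: 29 lactone diol (4β-OH, 4α-CH2OH)
Conditions: HF·pyridine, pyridine, THF, 0 °C → rt
Reagents that add atoms: none
Why: HF·pyridine removes the primary TBDPS ether, while the silylethyl ester, the lactone and the tertiary alcohol are stable to it.

**Lower half (ring C)**

Step 17
Reactants: 30 3-methylbutanal; 31 but-3-en-2-one
Product: 32 (2S)-5-oxo-2-(propan-2-yl)hexanal
Conditions: (S)-2-[methoxy(diphenyl)methyl]pyrrolidine (5 mol %), ethyl 3,4-dihydroxybenzoate (20 mol %), neat, 4 °C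
Reagents that add atoms: none
Why: Enamine-catalysed Michael addition of the aldehyde to the enone: the (S)-configured diarylprolinol ether forms the (E)-enamine and shields one face, so the enone adds to the other and the (S)-aldehyde should result.

Step 18
Reactants: 32 (2S)-5-oxo-2-(propan-2-yl)hexanal
Product: 34 (4S)-4-(propan-2-yl)cyclohex-2-en-1-one ((S)-cryptone), via aldol adduct 33 (not isolated)
Conditions: LiOH, i-PrOH, rt
Reagents that add atoms: none
Why: Base-mediated intramolecular aldol addition and dehydration (Robinson-type closure) gives the cyclohexenone.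

Step 19
Reactants: 34 (S)-cryptone
Product: 36 enol triflate (ring C: 1'α-vinyl, 6'β-isopropyl, 3'-OTf on C2'=C3'), via magnesium enolate 35 (not isolated)
Conditions: CH2=CHMgBr (1.5 equiv), CuBr·SMe2 (10 mol %), THF, −78 °C; then PhNTf2, −78 → 0 °C
Reagents that add atoms: vinylmagnesium bromide, C=C[Mg]Br; N-phenylbis(trifluoromethanesulfonimide), O=S(=O)(N(c1ccccc1)S(=O)(=O)C(F)(F)F)C(F)(F)F
Why: Copper-catalysed conjugate addition occurs anti to the neighbouring isopropyl group (trans), and O-triflation of the regiodefined enolate fixes the double bond between C2' and C3'.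

Step 20
Reactants: 36 enol triflate
Product: 38 aldehyde (1'α-CHO, 6'β-isopropyl, 3'-OTf), via ozonide 37 (not isolated)
Conditions: O3, CH2Cl2, −78 °C (indicator end-point); then Me2S, −78 °C → rt
Reagents that add atoms: ozone, [O-][O+]=O
Why: Ozone attacks the electron-rich monosubstituted vinyl group, while the strongly deactivated enol triflate double bond survives.

Step 21
Reactants: 38 aldehyde; 39 methyl prop-2-ynoate
Product: 41 Morita–Baylis–Hillman-type alcohol (1'α-CH(OH)C(=CH2)CO2Me, both carbinol epimers, 3'-OTf), via vinylalane 40 (not isolated)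
Conditions: 39 (1.5 equiv), i-Bu2AlH (1.5 equiv), HMPA, THF, 0 °C; then 38, 0 °C → rt
Reagents that add atoms: none
Why: Vinylalumination as in step 12 gives the adduct from the α-branched aldehyde under non-basic conditions that should not epimerise C1'; the carbinol centre is erased in step 23.

Step 22
Reactants: 41 Morita–Baylis–Hillman-type alcohol
Product: 42 diol (3'-CH2OH, 1'α-CH(OH)C(=CH2)CO2Me)
Conditions: Bu3SnCH2OH, Pd(PPh3)4 (5 mol %), LiCl, 1,4-dioxane, 100 °C
Reagents that add atoms: (tributylstannyl)methanol, OC[Sn](CCCC)(CCCC)CCCC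
Why: Stille coupling of the enol triflate with the hydroxymethylstannane installs the ring CH2OH directly, and an intramolecular Heck path is excluded because it would need a bridgehead alkene.

Step 23
Reactants: 42 diol
Product: 45 methyl (2E)-2-(hydroxymethyl)-3-[ring C: 3'-(hydroxymethyl)-6'β-isopropylcyclohex-2'-en-1'α-yl]prop-2-enoate, via diacetate 43 (not isolated), via transposed diacetate 44 (not isolated)
Conditions: Ac2O, Et3N, DMAP (cat.), THF, 0 °C; then DABCO (1 equiv), 60 °C; then MeOH, K2CO3, 0 °C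
Reagents that add atoms: none
Why: Acetylation, then amine-catalysed 1,3-transposition of the Morita–Baylis–Hillman acetate (SN2' then SN2 through the allylammonium salt) to the thermodynamically favoured primary acetate with the ring trans to the ester ((E)-geometry), then mild methanolysis of both acetates.

Step 24
Reactants: 45 (E)-diol ester
Product: 46 bis-TBS ether of 45
Conditions: TBSCl, imidazole, DMF, rt
Reagents that add atoms: tert-butyldimethylsilyl chloride, CC(C)(C)[Si](C)(C)Cl
Why: Standard silylation protects both primary allylic alcohols for the esterification.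

Step 25
Reactants: 46 bis-TBS methyl ester
Product: 47 (2E)-2-{[(tert-butyldimethylsilyl)oxy]methyl}-3-[3'-(TBSO-methyl)-6'β-isopropylcyclohex-2'-en-1'α-yl]prop-2-enoic acid
Conditions: Me3SnOH, 1,2-dichloroethane, 70 °C; dilute HCl work-up
Reagents that add atoms: trimethyltin hydroxide, C[Sn](C)(C)O
Why: Me3SnOH cleaves the methyl ester under near-neutral conditions, so the doubly allylic C1' hydrogen and the silyl ethers are not at risk.

**Union and deprotection**

Step 26
Reactants: 29 lactone diol; 47 lower acid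
Product: 49 protected target (ester at 4α-CH2O; two TBS ethers; silylethyl ester), via mixed anhydride 48 (not isolated)
Conditions: 2,4,6-trichlorobenzoyl chloride, Et3N, THF, rt; then 29, DMAP, toluene, rt
Reagents that add atoms: none
Why: Yamaguchi esterification acylates the primary neopentyl-type alcohol, while the tertiary C4 alcohol does not react.

Step 27
Reactants: 49 protected target
Product: 50 target CNP0361406.4
Conditions: Bu4NF (6 equiv), AcOH (4 equiv), THF, 0 °C → rt; citric acid work-up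
Reagents that add atoms: none
Why: Fluoride removes both TBS ethers and fragments the 2-(trimethylsilyl)ethyl ester to the free acid, and the AcOH buffer should keep the medium from epimerising C4a or opening the lactone.

**Compound list**

1 | tert-butyl(diphenyl)(prop-2-yn-1-yloxy)silane | C#CCO[Si](c1ccccc1)(c1ccccc1)C(C)(C)C | starting material
2 | lithium acetylide of 1 | [Li]C#CCO[Si](c1ccccc1)(c1ccccc1)C(C)(C)C | intermediate
3 | methyl 4-[(tert-butyldiphenylsilyl)oxy]but-2-ynoate | COC(=O)C#CCO[Si](c1ccccc1)(c1ccccc1)C(C)(C)C | intermediate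
4 | methyl (2Z)-3-{[(tert-butyldiphenylsilyl)oxy]methyl}penta-2,4-dienoate | C=C/C(CO[Si](c1ccccc1)(c1ccccc1)C(C)(C)C)=C/C(=O)OC | intermediate
5 | (2Z)-3-{[(tert-butyldiphenylsilyl)oxy]methyl}penta-2,4-dien-1-ol | C=C/C(CO[Si](c1ccccc1)(c1ccccc1)C(C)(C)C)=C/CO | intermediate
6 | (2Z)-1-[(tert-butyldimethylsilyl)oxy]-3-{[(tert-butyldiphenylsilyl)oxy]methyl}penta-2,4-diene | C=C/C(CO[Si](c1ccccc1)(c1ccccc1)C(C)(C)C)=C/CO[Si](C)(C)C(C)(C)C | intermediate
7 | (2E)-4-methylpent-2-enoic acid | CC(C)/C=C/C(=O)O | starting material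
8 | (4R)-4-benzyl-1,3-oxazolidin-2-one | O=C1N[C@H](Cc2ccccc2)CO1 | starting material
9 | (2E)-4-methylpent-2-enoic pivalic anhydride | CC(C)/C=C/C(=O)OC(=O)C(C)(C)C | intermediate
10 | (4R)-4-benzyl-3-[(2E)-4-methylpent-2-enoyl]-1,3-oxazolidin-2-one | CC(C)/C=C/C(=O)N1C(=O)OC[C@H]1Cc1ccccc1 | intermediate
11 | Diels–Alder adduct: ring-A cyclohex-3-ene, 1α-isopropyl, 8aβ-C(=O)-[(4R)-4-benzyl-2-oxo-oxazolidin-3-yl], 4aβ-CH2OTBS, 4-CH2OTBDPS | CC(C)[C@@H]1CC=C(CO[Si](c2ccccc2)(c2ccccc2)C(C)(C)C)[C@@H](CO[Si](C)(C)C(C)(C)C)[C@H]1C(=O)N1C(=O)OC[C@H]1Cc1ccccc1 | intermediate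
12 | peroxy acid corresponding to 13 | CC(C)[C@@H]1CC=C(CO[Si](c2ccccc2)(c2ccccc2)C(C)(C)C)[C@@H](CO[Si](C)(C)C(C)(C)C)[C@H]1C(=O)OO | intermediate
13 | ring-A acid: 1α-isopropyl, 8aβ-CO2H, 4aβ-CH2OTBS, 4-CH2OTBDPS, C3=C4 | CC(C)[C@@H]1CC=C(CO[Si](c2ccccc2)(c2ccccc2)C(C)(C)C)[C@@H](CO[Si](C)(C)C(C)(C)C)[C@H]1C(=O)O | intermediate
14 | bridged iodolactone: C8(=O)–O–C4 (4β-O), 3α-iodo, 4α-CH2OTBDPS, 4aβ-CH2OTBS, 1α-isopropyl | CC(C)[C@@H]1C[C@H](I)[C@](O2)(CO[Si](c3ccccc3)(c3ccccc3)C(C)(C)C)[C@@H](CO[Si](C)(C)C(C)(C)C)[C@H]1C2=O | intermediate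
15 | bridged γ-lactone: C8(=O)–O–C4 (4β-O), 4α-CH2OTBDPS, 4aβ-CH2OTBS, 1α-isopropyl | CC(C)[C@@H]1CC[C@](O2)(CO[Si](c3ccccc3)(c3ccccc3)C(C)(C)C)[C@@H](CO[Si](C)(C)C(C)(C)C)[C@H]1C2=O | intermediate
16 | bridged lactol of 15 (C8 hemiacetal, both anomers) | CC(C)[C@@H]1CC[C@](O2)(CO[Si](c3ccccc3)(c3ccccc3)C(C)(C)C)[C@@H](CO[Si](C)(C)C(C)(C)C)[C@H]1C2O | intermediate
17 | prop-2-ynoic acid | C#CC(=O)O | starting material
18 | 2-(trimethylsilyl)ethanol | C[Si](C)(C)CCO | starting material
19 | O-propioloyl-N,N'-dicyclohexylisourea | C#CC(=O)OC(=NC1CCCCC1)NC1CCCCC1 | intermediate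
20 | 2-(trimethylsilyl)ethyl prop-2-ynoate | C#CC(=O)OCC[Si](C)(C)C | intermediate
21 | bis(2-methylpropyl){1-[(2-(trimethylsilyl)ethoxy)carbonyl]ethenyl}aluminium | C=C(C(=O)OCC[Si](C)(C)C)[Al](CC(C)C)CC(C)C | intermediate
22 | diol: 8aβ-CH(OH)C(=CH2)CO2CH2CH2SiMe3 (C8 epimers), 4β-OH, 4α-CH2OTBDPS, 4aβ-CH2OTBS, 1α-isopropyl | CC(C)[C@@H]1CC[C@](O)(CO[Si](c2ccccc2)(c2ccccc2)C(C)(C)C)[C@@H](CO[Si](C)(C)C(C)(C)C)[C@H]1C(O)C(=C)C(=O)OCC[Si](C)(C)C | intermediate
23 | C8 acetate of 22 | CC(C)[C@@H]1CC[C@](O)(CO[Si](c2ccccc2)(c2ccccc2)C(C)(C)C)[C@@H](CO[Si](C)(C)C(C)(C)C)[C@H]1C(OC(C)=O)C(=C)C(=O)OCC[Si](C)(C)C | intermediate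
24 | 4aβ-CH2OH analogue of 23 | CC(C)[C@@H]1CC[C@](O)(CO[Si](c2ccccc2)(c2ccccc2)C(C)(C)C)[C@@H](CO)[C@H]1C(OC(C)=O)C(=C)C(=O)OCC[Si](C)(C)C | intermediate
25 | 4aβ-CHO analogue of 23 | CC(C)[C@@H]1CC[C@](O)(CO[Si](c2ccccc2)(c2ccccc2)C(C)(C)C)[C@@H](C=O)[C@H]1C(OC(C)=O)C(=C)C(=O)OCC[Si](C)(C)C | intermediate
26 | acetate acid: 4aβ-CO2H, 8aβ-CH(OAc)C(=CH2)CO2CH2CH2SiMe3, 4β-OH, 4α-CH2OTBDPS, 1α-isopropyl | CC(C)[C@@H]1CC[C@](O)(CO[Si](c2ccccc2)(c2ccccc2)C(C)(C)C)[C@@H](C(=O)O)[C@H]1C(OC(C)=O)C(=C)C(=O)OCC[Si](C)(C)C | intermediate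
27 | caesium salt of 26 | CC(C)[C@@H]1CC[C@](O)(CO[Si](c2ccccc2)(c2ccccc2)C(C)(C)C)[C@@H](C(=O)[O-])[C@H]1C(OC(C)=O)C(=C)C(=O)OCC[Si](C)(C)C.[Cs+] | intermediate
28 | ε-lactone (rings A and B, cis-fused): 7-CO2CH2CH2SiMe3, C7=C8, 4β-OH, 4α-CH2OTBDPS, 1α-isopropyl, 4aα-H, 8aα-H | CC(C)[C@@H]1CC[C@](O)(CO[Si](c3ccccc3)(c3ccccc3)C(C)(C)C)[C@H]2C(=O)OCC(C(=O)OCC[Si](C)(C)C)=C[C@@H]12 | intermediate
29 | lactone diol: as 28 with 4α-CH2OH | CC(C)[C@@H]1CC[C@](O)(CO)[C@H]2C(=O)OCC(C(=O)OCC[Si](C)(C)C)=C[C@@H]12 | intermediate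
30 | 3-methylbutanal | CC(C)CC=O | starting material
31 | but-3-en-2-one | CC(=O)C=C | starting material
32 | (2S)-5-oxo-2-(propan-2-yl)hexanal | CC(=O)CC[C@H](C=O)C(C)C | intermediate
33 | (4S)-3-hydroxy-4-(propan-2-yl)cyclohexan-1-one (carbinol epimers) | CC(C)[C@@H]1CCC(=O)CC1O | intermediate
34 | (4S)-4-(propan-2-yl)cyclohex-2-en-1-one | CC(C)[C@@H]1CCC(=O)C=C1 | intermediate
35 | bromomagnesium enolate: 1'α-vinyl, 6'β-isopropyl, 3'-OMgBr | C=C[C@@H]1C=C(O[Mg]Br)CC[C@H]1C(C)C | intermediate
36 | enol triflate: 1'α-vinyl, 6'β-isopropyl, 3'-OSO2CF3, C2'=C3' | C=C[C@@H]1C=C(OS(=O)(=O)C(F)(F)F)CC[C@H]1C(C)C | intermediate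
37 | 1,2,4-trioxolane (ozonide) of the vinyl group of 36 | C1OOC(O1)[C@@H]1C=C(OS(=O)(=O)C(F)(F)F)CC[C@H]1C(C)C | intermediate
38 | aldehyde: 1'α-CHO, 6'β-isopropyl, 3'-OSO2CF3 | O=C[C@@H]1C=C(OS(=O)(=O)C(F)(F)F)CC[C@H]1C(C)C | intermediate
39 | methyl prop-2-ynoate | C#CC(=O)OC | starting material
40 | [1-(methoxycarbonyl)ethenyl]bis(2-methylpropyl)aluminium | C=C(C(=O)OC)[Al](CC(C)C)CC(C)C | intermediate
41 | alcohol: 1'α-CH(OH)C(=CH2)CO2Me (carbinol epimers), 6'β-isopropyl, 3'-OSO2CF3 | C=C(C(=O)OC)C(O)[C@@H]1C=C(OS(=O)(=O)C(F)(F)F)CC[C@H]1C(C)C | intermediate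
42 | diol: 1'α-CH(OH)C(=CH2)CO2Me, 3'-CH2OH, 6'β-isopropyl | C=C(C(=O)OC)C(O)[C@@H]1C=C(CO)CC[C@H]1C(C)C | intermediate
43 | diacetate of 42 | C=C(C(=O)OC)C(OC(C)=O)[C@@H]1C=C(COC(C)=O)CC[C@H]1C(C)C | intermediate
44 | methyl (2E)-2-(acetoxymethyl)-3-[3'-(acetoxymethyl)-6'β-isopropylcyclohex-2'-en-1'α-yl]prop-2-enoate | COC(=O)/C(=C/[C@@H]1C=C(COC(C)=O)CC[C@H]1C(C)C)COC(C)=O | intermediate
45 | methyl (2E)-2-(hydroxymethyl)-3-[3'-(hydroxymethyl)-6'β-isopropylcyclohex-2'-en-1'α-yl]prop-2-enoate | COC(=O)/C(=C/[C@@H]1C=C(CO)CC[C@H]1C(C)C)CO | intermediate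
46 | bis-TBS ether of 45 | COC(=O)/C(=C/[C@@H]1C=C(CO[Si](C)(C)C(C)(C)C)CC[C@H]1C(C)C)CO[Si](C)(C)C(C)(C)C | intermediate
47 | (2E)-2-(TBSO-methyl)-3-[3'-(TBSO-methyl)-6'β-isopropylcyclohex-2'-en-1'α-yl]prop-2-enoic acid | OC(=O)/C(=C/[C@@H]1C=C(CO[Si](C)(C)C(C)(C)C)CC[C@H]1C(C)C)CO[Si](C)(C)C(C)(C)C | intermediate
48 | mixed anhydride of 47 with 2,4,6-trichlorobenzoic acid | O=C(OC(=O)c1c(Cl)cc(Cl)cc1Cl)/C(=C/[C@@H]1C=C(CO[Si](C)(C)C(C)(C)C)CC[C@H]1C(C)C)CO[Si](C)(C)C(C)(C)C | intermediate
49 | protected target: lactone 29 acylated at 4α-CH2O by acid 47 | CC(C)[C@@H]1CC[C@](O)(COC(=O)/C(=C/[C@@H]2C=C(CO[Si](C)(C)C(C)(C)C)CC[C@H]2C(C)C)CO[Si](C)(C)C(C)(C)C)[C@H]2C(=O)OCC(C(=O)OCC[Si](C)(C)C)=C[C@@H]12 | intermediate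
50 | target CNP0361406.4: cis-fused ε-lactone acid (7-CO2H, 4β-OH, 1α-isopropyl) esterified at 4α-CH2O with (2E)-2-(hydroxymethyl)-3-[3'-(hydroxymethyl)-6'β-isopropylcyclohex-2'-en-1'α-yl]prop-2-enoic acid | CC(C)[C@@H]1CC[C@](O)(COC(=O)/C(=C/[C@@H]2C=C(CO)CC[C@H]2C(C)C)CO)[C@H]2C(=O)OCC(C(=O)O)=C[C@@H]12 | target

**Totals and risks**

Total step count: 27. Longest linear sequence: 16 steps (1, 2, 3, 4, 6, 7, 8, 9, 10, 12, 13, 14, 15, 16, 26, 27).

Steps most likely to fail:

Step 15 (carboxylate SN2' ring closure). Risk: the conjugate addition to the acrylate terminus may be slow, so that intermolecular esterification or loss of acetate without ring closure takes over. Fallback: starting from 26, the acetate is first transposed by bromide (MgBr2·OEt2, THF, SN2') to the (Z)-2-(bromomethyl)acrylate acid F1, in which C8a and CH2Br are cis on the new C7=C8 bond. Caesium carboxylate alkylation at high dilution (Cs2CO3, DMF, 0.005 M; 7-exo-tet displacement at C6) should then give lactone 28, where the route is rejoined.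

Step 6 (Diels–Alder reaction). Risk: low reactivity of the β-isopropyl imide towards the trisubstituted diene, erosion of regio- or endo-control, or Lewis-acid cleavage of the silyl ethers. Fallback: iminium catalysis in place of the chelated auxiliary. Diene 6 and (2E)-4-methylpent-2-enal with the first-generation imidazolidinone (5R)-5-benzyl-2,2,3-trimethylimidazolidin-4-one hydrochloride (20 mol %) in MeCN/H2O should give the endo aldehyde F2 through attack on the same Cα face. Pinnick oxidation (NaClO2, NaH2PO4, 2-methylbut-2-ene, t-BuOH/H2O) converts it into acid 13, where the route is rejoined.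

Step 12 (vinylalumination of the lactol). Risk: incomplete opening of the bridged lactol, or hydride transfer instead of vinyl transfer. Fallback: starting from lactol 16, aldol addition of the lithium enolate of 2-(trimethylsilyl)ethyl 3-(phenylselanyl)propanoate (LDA, THF, −78 °C, excess) gives the β-hydroxy selenide F3. Oxidation (H2O2, pyridine, CH2Cl2, 0 °C) and selenoxide syn-elimination then reveal the α-methylene ester, giving diol 22, where the route is rejoined.

**Further compounds**

F1 | step 15 | (Z)-2-(bromomethyl)acrylate acid: 4aβ-CO2H, 8aβ-CH=C(CH2Br)CO2CH2CH2SiMe3 (C8a cis to CH2Br), 4β-OH, 4α-CH2OTBDPS, 1α-isopropyl | CC(C)[C@@H]1CC[C@](O)(CO[Si](c2ccccc2)(c2ccccc2)C(C)(C)C)[C@@H](C(=O)O)[C@H]1/C=C(\CBr)C(=O)OCC[Si](C)(C)C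
F2 | step 6 | ring-A aldehyde: 1α-isopropyl, 8aβ-CHO, 4aβ-CH2OTBS, 4-CH2OTBDPS, C3=C4 | CC(C)[C@@H]1CC=C(CO[Si](c2ccccc2)(c2ccccc2)C(C)(C)C)[C@@H](CO[Si](C)(C)C(C)(C)C)[C@H]1C=O
F3 | step 12 | β-hydroxy selenide: 8aβ-CH(OH)CH(CH2SePh)CO2CH2CH2SiMe3, 4β-OH, 4α-CH2OTBDPS, 4aβ-CH2OTBS, 1α-isopropyl | CC(C)[C@@H]1CC[C@](O)(CO[Si](c2ccccc2)(c2ccccc2)C(C)(C)C)[C@@H](CO[Si](C)(C)C(C)(C)C)[C@H]1C(O)C(C[Se]c1ccccc1)C(=O)OCC[Si](C)(C)C
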